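**Retrosynthetic overview**

- The strategy rests on ring A (C4a, C5, C6, C7, C8, C8a of the 2H-chromene), a fully substituted phloroglucinol ring with three different oxygens: OMe on C5, free OH on C7 and the pyran oxygen O1 on C8a, with the prenyl group on C8 between the last two.
- Late disconnections: the aryl–CO bond of the 1,2-dione (aryl Grignard on an α-keto Weinreb amide), and pyran ring B (O1–C2 and C4–C4a) by propargyl ether Claisen rearrangement from the C8a oxygen.
- The two-carbon oxalyl unit on C6 is brought in through the C7 hydroxyl (coumarandione closure with oxalyl chloride, opening with MeNHOMe).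
- Ring A is cut into diazoketone 4 (C4a, C5, C6, C7 and the OMe) and siloxyalkyne 9 (C8, C8a, prenyl and the protected oxygen), joined by a photo-Wolff vinylketene/ynol ether benzannulation.
- Ring order: ring A (step 4), a transient furandione ring (step 5, opened in step 6), pyran ring B (step 9); the 4-hydroxyphenyl ring is bought.

Key step: step 4

Remark and assumption: chromene numbering of the target is used for ring A throughout; ethyl 4-methylpent-3-enoate (5) is taken as purchasable, and because the ynolate homologation inserts one carbon, this six-carbon acid chain gives the seven-carbon ynol chain of 9.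

**Route**

Step 1
Reactants: 1 3,3-dimethoxybutan-2-one
Product: 2 3-methoxybut-3-en-2-one
Conditions: TsOH·H2O (cat.), hydroquinone (trace), neat, 140 °C, MeOH distilled off
Reagents that add atoms: none
Why: Acid-catalysed elimination of methanol from the α-keto ketal (ketal-to-enol-ether cracking, as used for pyruvate ketals to give 2-methoxyacrylates) should be driven to the enol ether by removal of methanol, the radical inhibitor guarding the polymerisable enone.

Step 2
Reactants: 2 3-methoxybut-3-en-2-one
Product: 4 1-diazo-3-methoxybut-3-en-2-one, via trifluoroacetyl diketone 3 (not isolated)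
Conditions: LiN(SiMe3)2, THF, −78 °C; CF3CO2CH2CF3; aq. HCl work-up, crude 3 carried on; then MsN3, Et3N, H2O, MeCN, rt
Reagents that add atoms: methanesulfonyl azide, CS(=O)(=O)N=[N+]=[N-]
Why: Detrifluoroacetylative diazo transfer: the kinetic methyl enolate undergoes Claisen trifluoroacetylation and the activated 1,3-diketone accepts the diazo group from the sulfonyl azide with loss of the trifluoroacetyl group, the standard way to α'-diazo enones.

Step 3
Reactants: 5 ethyl 4-methylpent-3-enoate; 6 triisopropylsilyl trifluoromethanesulfonate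
Product: 9 triisopropyl(5-methylhex-4-en-1-ynyloxy)silane, via dibromoketone enolate 7 (not isolated), via lithium ynolate 8 (not isolated)
Conditions: CH2Br2, lithium 2,2,6,6-tetramethylpiperidide, THF, −78 °C; then 5; LiN(SiMe3)2; n-BuLi, −78 °C to rt; then 6, −78 to 0 °C
Reagents that add atoms: dibromomethane, BrCBr
Why: Kowalski ester homologation stopped at the ynolate: LiCHBr2 adds to the ester, the dibromoketone enolate undergoes bromine–lithium exchange and carbenoid 1,2-shift of the prenyl group to the ynolate, and the bulky silyl triflate should capture it on oxygen.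

Step 4
Reactants: 4 1-diazo-3-methoxybut-3-en-2-one; 9 triisopropyl(5-methylhex-4-en-1-ynyloxy)silane
Product: 13 5-methoxy-2-(3-methylbut-2-enyl)-3-(triisopropylsilyloxy)phenol, via methoxyvinylketene 10 (not isolated), via vinylcyclobutenone 11 (not isolated), via dienylketene 12 (not isolated)
Conditions: hν (254 nm, low-pressure Hg lamp, Vycor), ClCH2CH2Cl, rt; then 80 °C
Reagents that add atoms: none
Why: Irradiation expels N2 from 4 and photo-Wolff shift of the 1-methoxyvinyl group gives vinylketene 10, which the electron-rich siloxyalkyne 9 should capture in a [2+2] cycloaddition (C7–C8 and C8a–C4a bonds) to cyclobutenone 11. Light or the thermal finish opens 11 by 4π electrocyclic cleavage to dienylketene 12, and ring A closes by 6π electrocyclisation (C6–C7 bond) followed by enolisation to the phenol. The closest known reaction is the Danheiser benzannulation in its photochemical diazoketone variant with siloxyalkynes, which gives resorcinol monosilyl ethers. No stereocentre remains, the single sp3 centre of 11 being lost on ring opening. The step needs one orientation of the [2+2] addition and preference for the alkyne over the prenyl alkene: the ynol ether is polarised so that its prenyl-bearing carbon is nucleophilic and bonds to the ketene carbonyl carbon, which places prenyl ortho and silyloxy meta to the new hydroxyl, and the trisubstituted alkene is far less reactive towards ketenes than the siloxyalkyne.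

Step 5
Reactants: 13 5-methoxy-2-(3-methylbut-2-enyl)-3-(triisopropylsilyloxy)phenol
Product: 15 4-methoxy-7-(3-methylbut-2-enyl)-6-(triisopropylsilyloxy)-1-benzofuran-2,3-dione, via aryl chlorooxalate 14 (not isolated)
Conditions: (COCl)2 (excess), Et2O, 0 to 35 °C, N2 purge
Reagents that add atoms: oxalyl chloride, O=C(Cl)C(=O)Cl
Why: O-acylation of the C7 hydroxyl followed by intramolecular Friedel–Crafts acylation at C6, the only free ortho position and activated by the ortho methoxyl and para silyloxy group, should close the coumarandione without Lewis acid as it does for 3,5-dimethoxyphenol.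

Step 6
Reactants: 15 4-methoxy-7-(3-methylbut-2-enyl)-6-(triisopropylsilyloxy)-1-benzofuran-2,3-dione
Product: 16 2-[2-hydroxy-6-methoxy-3-(3-methylbut-2-enyl)-4-(triisopropylsilyloxy)phenyl]-N-methoxy-N-methyl-2-oxoacetamide
Conditions: MeNHOMe·HCl, Et3N, CH2Cl2, 0 °C to rt
Reagents that add atoms: N,O-dimethylhydroxylamine hydrochloride, CNOC.Cl
Why: Aminolysis of the lactone carbonyl, an activated aryl ester, should open the furandione to the 2-hydroxyaryl α-keto Weinreb amide, the known mode of amine attack on coumarandiones.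

Step 7
Reactants: 16 2-[2-hydroxy-6-methoxy-3-(3-methylbut-2-enyl)-4-(triisopropylsilyloxy)phenyl]-N-methoxy-N-methyl-2-oxoacetamide
Product: 17 2-[2,4-dihydroxy-6-methoxy-3-(3-methylbut-2-enyl)phenyl]-N-methoxy-N-methyl-2-oxoacetamide
Conditions: Bu4NF, THF, 0 °C; aq. NH4Cl
Reagents that add atoms: none
Why: Fluoride cleavage of the aryl silyl ether frees the C8a hydroxyl, the other functional groups being inert to fluoride.

Step 8
Reactants: 17 2-[2,4-dihydroxy-6-methoxy-3-(3-methylbut-2-enyl)phenyl]-N-methoxy-N-methyl-2-oxoacetamide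
Product: 18 2-[2-hydroxy-6-methoxy-3-(3-methylbut-2-enyl)-4-(2-methylbut-3-yn-2-yloxy)phenyl]-N-methoxy-N-methyl-2-oxoacetamide
Conditions: 3-chloro-3-methylbut-1-yne, DBU, CuCl2·2H2O (cat.), MeCN, 0 °C
Reagents that add atoms: 3-chloro-3-methylbut-1-yne, CC(C)(Cl)C#C
Why: Copper-catalysed propargylic etherification of a phenol should take place only at the C8a hydroxyl, which is para to the C6 keto group and the more acidic one, because the C7 hydroxyl is tied up in a hydrogen bond to that ketone.

Step 9
Reactants: 18 2-[2-hydroxy-6-methoxy-3-(3-methylbut-2-enyl)-4-(2-methylbut-3-yn-2-yloxy)phenyl]-N-methoxy-N-methyl-2-oxoacetamide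
Product: 20 2-[7-hydroxy-5-methoxy-2,2-dimethyl-8-(3-methylbut-2-enyl)-2H-chromen-6-yl]-N-methoxy-N-methyl-2-oxoacetamide, via allenylphenol 19 (not isolated)
Conditions: o-xylene, 140 °C
Reagents that add atoms: none
Why: Aromatic propargyl Claisen rearrangement to C4a, the only unsubstituted ortho position, gives the allenylphenol, and 1,5-hydrogen shift with oxa-6π electrocyclisation should close the 2,2-dimethyl-2H-chromene (ring B).

Step 10
Reactants: 21 4-bromophenol
Product: 22 (4-bromophenoxy)(tert-butyl)dimethylsilane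
Conditions: TBSCl, imidazole, DMF, rt
Reagents that add atoms: tert-butyldimethylsilyl chloride, CC(C)(C)[Si](C)(C)Cl
Why: Standard imidazole-promoted silylation masks the phenol so that the aryl bromide can be turned into a Grignard reagent.

Step 11
Reactants: 20 2-[7-hydroxy-5-methoxy-2,2-dimethyl-8-(3-methylbut-2-enyl)-2H-chromen-6-yl]-N-methoxy-N-methyl-2-oxoacetamide; 22 (4-bromophenoxy)(tert-butyl)dimethylsilane
Product: 24 1-[4-(tert-butyldimethylsilyloxy)phenyl]-2-[7-hydroxy-5-methoxy-2,2-dimethyl-8-(3-methylbut-2-enyl)-2H-chromen-6-yl]ethane-1,2-dione, via arylmagnesium bromide 23 (not isolated)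
Conditions: 22, Mg, THF, 40 °C; then added (2.5 equiv) to 20, THF, −78 to 0 °C; aq. NH4Cl
Reagents that add atoms: none
Why: Weinreb ketone synthesis on an α-keto Weinreb amide (a known route to unsymmetrical 1,2-diketones): the first equivalent of Grignard reagent forms the magnesium phenoxide, which further deactivates the already hindered, doubly ortho-substituted aryl ketone, so the second should add to the amide carbonyl and stop at the chelated tetrahedral adduct.

Step 12
Reactants: 24 1-[4-(tert-butyldimethylsilyloxy)phenyl]-2-[7-hydroxy-5-methoxy-2,2-dimethyl-8-(3-methylbut-2-enyl)-2H-chromen-6-yl]ethane-1,2-dione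
Product: 25 Derrisdione A
Conditions: Bu4NF, AcOH, THF, 0 °C
Reagents that add atoms: none
Why: Buffered fluoride cleavage of the aryl silyl ether, made labile by the para acyl group, should free the last phenol without touching the dione, the prenyl group or the chromene.

**Compound list**

1 | 3,3-dimethoxybutan-2-one | CC(=O)C(C)(OC)OC | starting material
2 | 3-methoxybut-3-en-2-one | COC(=C)C(C)=O | intermediate
3 | 1,1,1-trifluoro-5-methoxyhex-5-ene-2,4-dione | COC(=C)C(=O)CC(=O)C(F)(F)F | intermediate (not isolated)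
4 | 1-diazo-3-methoxybut-3-en-2-one | COC(=C)C(=O)C=[N+]=[N-] | intermediate
5 | ethyl 4-methylpent-3-enoate | CCOC(=O)CC=C(C)C | starting material
6 | triisopropylsilyl trifluoromethanesulfonate | CC(C)[Si](OS(=O)(=O)C(F)(F)F)(C(C)C)C(C)C | starting material
7 | lithium 1,1-dibromo-5-methylhexa-1,4-dien-2-olate | [Li+].[O-]C(CC=C(C)C)=C(Br)Br | intermediate (not isolated)
8 | lithium 5-methylhex-4-en-1-yn-1-olate | [Li+].[O-]C#CCC=C(C)C | intermediate (not isolated)
9 | triisopropyl(5-methylhex-4-en-1-ynyloxy)silane | CC(C)=CCC#CO[Si](C(C)C)(C(C)C)C(C)C | intermediate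
10 | 3-methoxybuta-1,3-dien-1-one (methoxyvinylketene) | COC(=C)C=C=O | intermediate (not isolated)
11 | 4-(1-methoxyethenyl)-2-(3-methylbut-2-enyl)-3-(triisopropylsilyloxy)cyclobut-2-en-1-one (racemic) | COC(=C)C1C(=O)C(CC=C(C)C)=C1O[Si](C(C)C)(C(C)C)C(C)C | intermediate (not isolated)
12 | (3E)-5-methoxy-2-(3-methylbut-2-enyl)-3-(triisopropylsilyloxy)hexa-1,3,5-trien-1-one | O=C=C(CC=C(C)C)/C(O[Si](C(C)C)(C(C)C)C(C)C)=C\C(OC)=C | intermediate (not isolated)
13 | 5-methoxy-2-(3-methylbut-2-enyl)-3-(triisopropylsilyloxy)phenol | COc1cc(O)c(CC=C(C)C)c(O[Si](C(C)C)(C(C)C)C(C)C)c1 | intermediate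
14 | 5-methoxy-2-(3-methylbut-2-enyl)-3-(triisopropylsilyloxy)phenyl 2-chloro-2-oxoacetate | COc1cc(OC(=O)C(Cl)=O)c(CC=C(C)C)c(O[Si](C(C)C)(C(C)C)C(C)C)c1 | intermediate (not isolated)
15 | 4-methoxy-7-(3-methylbut-2-enyl)-6-(triisopropylsilyloxy)-1-benzofuran-2,3-dione | COc1cc(O[Si](C(C)C)(C(C)C)C(C)C)c(CC=C(C)C)c2OC(=O)C(=O)c12 | intermediate
16 | 2-[2-hydroxy-6-methoxy-3-(3-methylbut-2-enyl)-4-(triisopropylsilyloxy)phenyl]-N-methoxy-N-methyl-2-oxoacetamide | COc1cc(O[Si](C(C)C)(C(C)C)C(C)C)c(CC=C(C)C)c(O)c1C(=O)C(=O)N(C)OC | intermediate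
17 | 2-[2,4-dihydroxy-6-methoxy-3-(3-methylbut-2-enyl)phenyl]-N-methoxy-N-methyl-2-oxoacetamide | COc1cc(O)c(CC=C(C)C)c(O)c1C(=O)C(=O)N(C)OC | intermediate
18 | 2-[2-hydroxy-6-methoxy-3-(3-methylbut-2-enyl)-4-(2-methylbut-3-yn-2-yloxy)phenyl]-N-methoxy-N-methyl-2-oxoacetamide | COc1cc(OC(C)(C)C#C)c(CC=C(C)C)c(O)c1C(=O)C(=O)N(C)OC | intermediate
19 | 2-[2,4-dihydroxy-6-methoxy-5-(3-methylbuta-1,2-dienyl)-3-(3-methylbut-2-enyl)phenyl]-N-methoxy-N-methyl-2-oxoacetamide | COc1c(C=C=C(C)C)c(O)c(CC=C(C)C)c(O)c1C(=O)C(=O)N(C)OC | intermediate (not isolated)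
20 | 2-[7-hydroxy-5-methoxy-2,2-dimethyl-8-(3-methylbut-2-enyl)-2H-chromen-6-yl]-N-methoxy-N-methyl-2-oxoacetamide | COc1c2c(c(CC=C(C)C)c(O)c1C(=O)C(=O)N(C)OC)OC(C)(C)C=C2 | intermediate
21 | 4-bromophenol | Oc1ccc(Br)cc1 | starting material
22 | (4-bromophenoxy)(tert-butyl)dimethylsilane | CC(C)(C)[Si](C)(C)Oc1ccc(Br)cc1 | intermediate
23 | [4-(tert-butyldimethylsilyloxy)phenyl]magnesium bromide | CC(C)(C)[Si](C)(C)Oc1ccc([Mg]Br)cc1 | intermediate (not isolated)
24 | 1-[4-(tert-butyldimethylsilyloxy)phenyl]-2-[7-hydroxy-5-methoxy-2,2-dimethyl-8-(3-methylbut-2-enyl)-2H-chromen-6-yl]ethane-1,2-dione | COc1c2c(c(CC=C(C)C)c(O)c1C(=O)C(=O)c1ccc(O[Si](C)(C)C(C)(C)C)cc1)OC(C)(C)C=C2 | intermediate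
25 | Derrisdione A, 1-[7-hydroxy-5-methoxy-2,2-dimethyl-8-(3-methylbut-2-enyl)-2H-chromen-6-yl]-2-(4-hydroxyphenyl)ethane-1,2-dione | COc1c2c(c(CC=C(C)C)c(O)c1C(=O)C(=O)c1ccc(O)cc1)OC(C)(C)C=C2 | target

**Step count**

Total steps: 12. Longest linear sequence: 10 steps (steps 1, 2, 4, 5, 6, 7, 8, 9, 11, 12).

**Steps most likely to fail**

1. Step 4 (benzannulation). The unsubstituted vinylketene may be consumed by dimerisation, or by O-acylation of phenol already formed, faster than the alkyne captures it, and prolonged short-wave irradiation may degrade the siloxyalkyne. The fallback builds the same phenol by directed metalation; it sets out from silyl triflate 6 and bought 5-methoxyresorcinol and comes back at 13. 5-Methoxyresorcinol is protected with MOMCl/i-Pr2NEt as 1-methoxy-3,5-bis(methoxymethoxy)benzene F1. n-BuLi in THF at 0 °C should lithiate the position between the two acetal groups to give [4-methoxy-2,6-bis(methoxymethoxy)phenyl]lithium F2, which is alkylated by 1-bromo-3-methylbut-2-ene with CuBr·SMe2 as catalyst to 5-methoxy-1,3-bis(methoxymethoxy)-2-(3-methylbut-2-enyl)benzene F3. Dilute HCl in MeOH at rt removes both acetals to give the symmetrical 5-methoxy-2-(3-methylbut-2-enyl)benzene-1,3-diol F4. One equivalent of 6 with 2,6-lutidine in CH2Cl2 at −78 °C silylates one of the two equivalent hydroxyls to give 13, with bis-silyl ether and unreacted diol recycled.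

2. Step 5 (coumarandione closure). After O-acylation the ring closure at C6 may stall, and the hydrogen chloride released may add across the prenyl double bond or trigger its cyclisation. The fallback installs the keto amide by directed ortho-metalation under basic conditions; it sets out from 13 and comes back at 16. Phenol 13 is protected with MOMCl/i-Pr2NEt as triisopropyl[5-methoxy-3-(methoxymethoxy)-2-(3-methylbut-2-enyl)phenoxy]silane F5. n-BuLi in THF at 0 °C should lithiate C6, flanked by the acetal and the methoxyl, to give [6-methoxy-2-(methoxymethoxy)-3-(3-methylbut-2-enyl)-4-(triisopropylsilyloxy)phenyl]lithium F6. Inverse addition of F6 to excess N,N'-dimethoxy-N,N'-dimethyloxalamide at −78 °C gives N-methoxy-2-[6-methoxy-2-(methoxymethoxy)-3-(3-methylbut-2-enyl)-4-(triisopropylsilyloxy)phenyl]-N-methyl-2-oxoacetamide F7. ZnBr2 and n-PrSH in CH2Cl2 at 0 °C remove the acetal, which sits ortho to the ketone, to give 16.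

3. Step 3 (ynolate formation). Deprotonation of the doubly activated C2 methylene of the β,γ-unsaturated ester, with drift of the double bond into conjugation, may compete with carbonyl addition of LiCHBr2. The fallback makes the ynolate by oxygenation of an acetylide; it replaces ester 5 by bought 1-bromo-3-methylbut-2-ene and ethynylmagnesium bromide, uses triflate 6, and comes back at ynolate 8 and so at 9. CuCl-catalysed coupling of the two bought reagents in THF gives 5-methylhex-4-en-1-yne F8. n-BuLi in THF at −78 °C gives lithium 5-methylhex-4-en-1-yn-1-ide F9. Lithium tert-butyl peroxide (from t-BuOOH and LiN(SiMe3)2), −78 to 0 °C, should oxidise F9 to ynolate 8, which is silylated with 6 as in step 3 to give 9.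

**Further compounds**

F1 | step 4 | 1-methoxy-3,5-bis(methoxymethoxy)benzene | COCOc1cc(OC)cc(OCOC)c1
F2 | step 4 | [4-methoxy-2,6-bis(methoxymethoxy)phenyl]lithium | [Li]c1c(OCOC)cc(OC)cc1OCOC
F3 | step 4 | 5-methoxy-1,3-bis(methoxymethoxy)-2-(3-methylbut-2-enyl)benzene | COCOc1cc(OC)cc(OCOC)c1CC=C(C)C
F4 | step 4 | 5-methoxy-2-(3-methylbut-2-enyl)benzene-1,3-diol | COc1cc(O)c(CC=C(C)C)c(O)c1
F5 | step 5 | triisopropyl[5-methoxy-3-(methoxymethoxy)-2-(3-methylbut-2-enyl)phenoxy]silane | COCOc1cc(OC)cc(O[Si](C(C)C)(C(C)C)C(C)C)c1CC=C(C)C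
F6 | step 5 | [6-methoxy-2-(methoxymethoxy)-3-(3-methylbut-2-enyl)-4-(triisopropylsilyloxy)phenyl]lithium | [Li]c1c(OC)cc(O[Si](C(C)C)(C(C)C)C(C)C)c(CC=C(C)C)c1OCOC
F7 | step 5 | N-methoxy-2-[6-methoxy-2-(methoxymethoxy)-3-(3-methylbut-2-enyl)-4-(triisopropylsilyloxy)phenyl]-N-methyl-2-oxoacetamide | COCOc1c(CC=C(C)C)c(O[Si](C(C)C)(C(C)C)C(C)C)cc(OC)c1C(=O)C(=O)N(C)OC
F8 | step 3 | 5-methylhex-4-en-1-yne | CC(C)=CCC#C
F9 | step 3 | lithium 5-methylhex-4-en-1-yn-1-ide | [Li]C#CCC=C(C)C
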